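**Retrosynthetic overview**
- The CH2–O(coumarin) ether bond is cut to umbelliferone plus a primary B-alkyl-9-BBN; it is closed by a light-driven, copper-mediated C(sp3)–O coupling.
- The alkylborane comes from syn hydroboration of an exocyclic 1,3-diene, which sets C1 (carvone numbering) under control of C5/C6.
- The diene comes from a hindered enone by methylenation; the ester comes from (R)-2-methylbutanoic acid and (5R)-5-hydroxy-2,6,6-trimethylcyclohex-2-enone.
- The C5–O bond comes from the isopropenyl group of 6,6-dimethylcarvone (ozonolysis/Criegee rearrangement, retention), itself from (R)-carvone by two α'-methylations.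
- No ring is formed: the cyclohexene is bought in (R)-carvone and the coumarin in umbelliferone.

Assumption: (R)-2-methylbutanoic acid, the enantiomer the target SMILES requires, is bought enantiopure, as are (R)-(−)-carvone and umbelliferone.

**Step 1**
Reactants: 1 (R)-(−)-carvone
Product: 3 (5S)-2,6,6-trimethyl-5-(prop-1-en-2-yl)cyclohex-2-en-1-one (6,6-dimethylcarvone), via trans-6-methylcarvone 2 (not isolated)
Conditions: LiN(iPr)2 (1.1 equiv), THF, −78 °C, then MeI (1.1 equiv), −78 → 0 °C; recool, LiN(iPr)2 (1.3 equiv), −78 °C, then MeI (2 equiv), −78 °C → rt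
Reagents that add atoms: iodomethane, CI
Why: Kinetic deprotonation of the enone with the lithium amide occurs only at C6 (α'), and two rounds of enolate alkylation build the gem-dimethyl group while the C5 stereocentre bought in carvone is untouched (its descriptor changes from R to S only through CIP priorities, and the C6 centre of 2 is erased by the second methylation).

**Step 2**
Reactants: 3 (5S)-2,6,6-trimethyl-5-(prop-1-en-2-yl)cyclohex-2-en-1-one
Product: 6 (5R)-5-hydroxy-2,6,6-trimethylcyclohex-2-en-1-one, via methoxy hydroperoxide 4 (not isolated), via enone acetate 5 (not isolated)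
Conditions: O3, CH2Cl2/MeOH, −78 °C (indicator end point); Ac2O, Et3N, 4-(dimethylamino)pyridine (cat.), CH2Cl2, 0 °C → rt; concentrate, then TsOH·H2O (cat.), MeOH, 40 °C
Reagents that add atoms: ozone, [O-][O+]=O
Why: Ozone cleaves the electron-rich isopropenyl group in preference to the enone C=C, methanol traps the ketone oxide as 4, and the derived peracetate undergoes Criegee rearrangement in which C5 migrates to oxygen with retention to give 5, which is unmasked by acid-catalysed methanolysis (non-basic, to avoid retro-aldol opening of the β-ketol).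

**Step 3**
Reactants: 6 (5R)-5-hydroxy-2,6,6-trimethylcyclohex-2-en-1-one; 7 (R)-2-methylbutanoic acid
Product: 8 (1R)-2,2,4-trimethyl-3-oxocyclohex-4-en-1-yl (2R)-2-methylbutanoate
Conditions: DCC, 4-(dimethylamino)pyridine (0.2 equiv), CH2Cl2, 0 °C → rt
Reagents that add atoms: none
Why: Steglich esterification acylates the hindered secondary alcohol under near-neutral conditions that touch neither the carbinol centre nor the bought α-stereocentre of the acid, and the ester also blocks retro-aldol chemistry in later steps.

**Step 4**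
Reactants: 8 (1R)-2,2,4-trimethyl-3-oxocyclohex-4-en-1-yl (2R)-2-methylbutanoate
Product: 9 (1R)-2,2,4-trimethyl-3-methylidenecyclohex-4-en-1-yl (2R)-2-methylbutanoate
Conditions: Zn, CH2Br2, TiCl4 (preformed reagent), THF/CH2Cl2, 0 °C → rt
Reagents that add atoms: dibromomethane, BrCBr
Why: Lombardo methylenation uses a non-basic, oxophilic zinc/titanium methylene reagent that converts hindered, base-sensitive ketones into exocyclic alkenes and ignores esters, so the vinylogous E1cB loss of the C5 carboxylate that a basic Wittig ylide could trigger is avoided.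

**Step 5**
Reactants: 9 (1R)-2,2,4-trimethyl-3-methylidenecyclohex-4-en-1-yl (2R)-2-methylbutanoate; 10 umbelliferone (7-hydroxycoumarin)
Product: 12 (1R,3S)-2,2,4-trimethyl-3-{[(2-oxo-2H-chromen-7-yl)oxy]methyl}cyclohex-4-en-1-yl (2R)-2-methylbutanoate (CNP0199249.1), via B-alkyl-9-BBN 11 (not isolated)
Conditions: 9-BBN (1.3 equiv), THF, 0 °C → rt; then KOtBu (2.5 equiv), 10 (1.5 equiv), Cu(OAc)2 (2.2 equiv), 1,10-phenanthroline (0.3 equiv), Ir(ppy)3 (2 mol%), THF/DMF, N2, blue LED (450 nm), rt
Reagents that add atoms: none
Why: Proposed new method: 9-BBN adds only to the exocyclic C=CH2 (boron to CH2, concerted syn addition, so hydrogen cannot end at C3) and delivers hydrogen to C1 from the face opposite the C5 acyloxy group and the pseudo-axial C6 methyl, placing the CH2B arm cis to the ester so that C1 is controlled by the carvone-derived C5; the tert-butoxide ate complex of 11 then transfers its primary alkyl group to a divalent copper aryloxide of 10, photoexcited Ir(ppy)3 is quenched by Cu(OAc)2 and the resulting tetravalent iridium oxidises the alkyl copper aryloxide to trivalent copper, which reductively eliminates the C(sp3)–O bond faster than β-hydride loss and without any SN2 at the neopentyl-type carbon; the closest known reaction types are the visible-light-accelerated Chan–Lam coupling of arylboronic acids, Chan–Lam O-methylation and O-cyclopropylation of phenols, and hydroboration followed by copper-catalysed amination of B-alkyl-9-BBN reagents (formal anti-Markovnikov hydroamination), none shown for a β-hydrogen-bearing primary alkylborane with a phenol.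

**Compound list**
1 | (R)-(−)-carvone, (5R)-2-methyl-5-(prop-1-en-2-yl)cyclohex-2-en-1-one | C=C(C)[C@@H]1CC=C(C)C(=O)C1 | starting material
2 | (5R,6S)-2,6-dimethyl-5-(prop-1-en-2-yl)cyclohex-2-en-1-one (trans-6-methylcarvone, major C6 epimer; the minor epimer converges to 3) | C=C(C)[C@@H]1CC=C(C)C(=O)[C@H]1C | intermediate
3 | (5S)-2,6,6-trimethyl-5-(prop-1-en-2-yl)cyclohex-2-en-1-one (6,6-dimethylcarvone) | C=C(C)[C@@H]1CC=C(C)C(=O)C1(C)C | intermediate
4 | (5R)-5-(1-hydroperoxy-1-methoxyethyl)-2,6,6-trimethylcyclohex-2-en-1-one (both epimers at the side-chain carbon) | COC(C)(OO)[C@@H]1CC=C(C)C(=O)C1(C)C | intermediate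
5 | (1R)-2,2,4-trimethyl-3-oxocyclohex-4-en-1-yl acetate | CC(=O)O[C@@H]1CC=C(C)C(=O)C1(C)C | intermediate
6 | (5R)-5-hydroxy-2,6,6-trimethylcyclohex-2-en-1-one | O[C@@H]1CC=C(C)C(=O)C1(C)C | intermediate
7 | (R)-2-methylbutanoic acid | CC[C@@H](C)C(=O)O | starting material
8 | (1R)-2,2,4-trimethyl-3-oxocyclohex-4-en-1-yl (2R)-2-methylbutanoate | CC[C@@H](C)C(=O)O[C@@H]1CC=C(C)C(=O)C1(C)C | intermediate
9 | (1R)-2,2,4-trimethyl-3-methylidenecyclohex-4-en-1-yl (2R)-2-methylbutanoate | CC[C@@H](C)C(=O)O[C@@H]1CC=C(C)C(=C)C1(C)C | intermediate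
10 | umbelliferone (7-hydroxy-2H-chromen-2-one) | Oc1ccc2ccc(=O)oc2c1 | starting material
11 | (1R,3S)-3-[(9-borabicyclo[3.3.1]nonan-9-yl)methyl]-2,2,4-trimethylcyclohex-4-en-1-yl (2R)-2-methylbutanoate | CC[C@@H](C)C(=O)O[C@@H]1CC=C(C)[C@H](CB2C3CCCC2CCC3)C1(C)C | intermediate
12 | (1R,3S)-2,2,4-trimethyl-3-{[(2-oxo-2H-chromen-7-yl)oxy]methyl}cyclohex-4-en-1-yl (2R)-2-methylbutanoate | CC[C@@H](C)C(=O)O[C@@H]1CC=C(C)[C@H](COc2ccc3ccc(=O)oc3c2)C1(C)C | target

**Step count and risks**
Total steps: 5. Longest linear sequence: 5 (1 → 3 → 6 → 8 → 9 → 12).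

Three steps most likely to fail:

1. Step 5 (the new coupling). The likely failure modes are protodeboronation or β-hydride loss at copper, oxidation of the 9-BBN cage, sensitised [2+2] dimerisation of the coumarin, and an insufficient cis:trans ratio in the hydroboration. The fallback uses only known chemistry and sets out from 9. Hydroborate with 9-BBN as above and oxidise the borane 11 with NaBO3·4H2O (THF/H2O, rt) to the primary alcohol (1R,3S)-3-(hydroxymethyl)-2,2,4-trimethylcyclohex-4-en-1-yl (2R)-2-methylbutanoate F1, and remove any minor C1 epimer by chromatography. Then O-arylate F1 with commercial 7-bromocoumarin (O=c1ccc2ccc(Br)cc2o1) by the established nickel/photoredox aryl etherification (NiCl2·dimethoxyethane, 4,4'-di-tert-butyl-2,2'-bipyridine, Ir[dF(CF3)ppy]2(dtbbpy)PF6, quinuclidine, K2CO3, MeCN, blue LED). This forms the aryl C–O bond at nickel, again with no substitution at the hindered CH2, and returns to the route at 12.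

2. Step 4 (methylenation of a ketone flanked by a quaternary carbon and a methyl-bearing sp2 carbon). The reagent may be too sluggish. The fallback sets out from 8. Add Me3SiCH2Li/CeCl3 (THF, −78 °C; the organocerium adds 1,2 to hindered, enolisable ketones and spares the hindered ester at this temperature) to give the β-hydroxysilane (1R)-3-hydroxy-2,2,4-trimethyl-3-[(trimethylsilyl)methyl]cyclohex-4-en-1-yl (2R)-2-methylbutanoate F2, either C3 epimer. Acid-induced Peterson elimination (TsOH cat., CH2Cl2) then returns to the route at 9.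

3. Step 2 (one-pot Criegee rearrangement and unmasking of the β-ketol). The Criegee stage is well behaved, but the free β-hydroxy ketone 6 may be formed slowly or suffer retro-aldol opening, which would racemise C5. The fallback stops the sequence at the acetate and sets out from isolated 5. Methylenate 5 (Zn, CH2Br2, TiCl4) to the acetoxy diene (1R)-2,2,4-trimethyl-3-methylidenecyclohex-4-en-1-yl acetate F3. Cleave the acetate now that no ketone is present (K2CO3, MeOH, rt) to the dienol (1R)-2,2,4-trimethyl-3-methylidenecyclohex-4-en-1-ol F4. Esterify F4 with 7 (DCC, 4-(dimethylamino)pyridine), which returns to the route at 9.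

**Further compounds**
F1 | step 5 | (1R,3S)-3-(hydroxymethyl)-2,2,4-trimethylcyclohex-4-en-1-yl (2R)-2-methylbutanoate | CC[C@@H](C)C(=O)O[C@@H]1CC=C(C)[C@H](CO)C1(C)C
F2 | step 4 | (1R)-3-hydroxy-2,2,4-trimethyl-3-[(trimethylsilyl)methyl]cyclohex-4-en-1-yl (2R)-2-methylbutanoate (C3 epimers) | CC[C@@H](C)C(=O)O[C@@H]1CC=C(C)C(O)(C[Si](C)(C)C)C1(C)C
F3 | step 2 | (1R)-2,2,4-trimethyl-3-methylidenecyclohex-4-en-1-yl acetate | CC(=O)O[C@@H]1CC=C(C)C(=C)C1(C)C
F4 | step 2 | (1R)-2,2,4-trimethyl-3-methylidenecyclohex-4-en-1-ol | O[C@@H]1CC=C(C)C(=C)C1(C)C
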